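The earlier runs and the new flask are simulated for an exercise; scatter was added.

**The choice.** I decide to read this flask from its two earlier runs, not from a fitted scheme. D is the substrate, E the product, L and Q the other products, and Z the species formed on the way.

| setting | zeta | beta | flask |
|---|---|---|---|
| D | 0.049 M | 0.19 M | 0.097 M |
| remark | run made earlier | run made earlier |  |
| time |  |  | 15 h |

- zeta (time / h: E / %, D / %): 0.667: 12.3, 75.7; 1.33: 18.7, 61.2; 2.50: 21.7, 47.6; 5.00: 18.4, 34.9; 8.00: 13.1, 26.2; 15.0: 7.2, 16.6
- beta (time / h: E / %, D / %): 0.667: 13.4, 70.9; 1.33: 20.3, 54.2; 2.50: 26.3, 38.6; 5.00: 26.1, 28.1; 8.00: 20.3, 23.6; 15.0: 12.4, 16.4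

(standard deviation of a reading: 0.3 percentage points)

- in percentages every species weighs as the D in it: one Z counts as two
- for E the Z are counted in
- candidate steps: D <-> E; D <-> L; E <-> L; E -> Q; D + E <-> Z
- in an amount of E, one Z counts as one E

- time up to 15 h at which E stands highest
- the amount of E, in percent of the D charged, at that time

**Rule of thumb.** At fixed temperature, percent curves of first-order steps do not shift with the charge, so the bench answer is to copy a run. Zeta's highest reading, 21.7 % at 2.50 h, would then stand for the flask.

**Its border.** Beta reads 26.3 % at that same time, 4.6 percentage points above zeta, with a scatter of 0.3 points, so copying fails here. The height changes by a factor of 1.21 for a charge factor of 3.88. Among the candidate steps, D + E <-> Z is the second-order one.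

**Charge position.** So I place the flask on the logarithm of the charge. The ln of its charge over zeta's, divided by the ln of beta's charge over zeta's, is 0.504, the charge position. Zeta's reading at 2.50 h plus that share of the gap gives 24.0 %, which I take as my estimate of the height. For the time, I read zeta's top near 2.50 h and beta's between its nearly equal readings, near 3.75 h. The same share gives 3.13 h.

**The result.** The forecast gives 24.2 % at 3 h, noting that “The top is broad”. The flask gives 24.4 % at 2.94 h, against my height of 24.0 % and my time of 3.13 h. At that time Z stands at 26.7 % of the D charged, each Z weighing as two D. Applied to the last readings of zeta and beta, the charge position gives 9.82 % of E, and the flask holds 9.13 % at 15.0 h.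

    D ⇌ E (K = 0.480, k = 0.240 h⁻¹)
    D ⇌ L (K = 2.90, k = 0.0870 h⁻¹)
    E ⇌ L (k = 0.150 h⁻¹)
    E → Q (k = 0.260 h⁻¹)
    D + E ⇌ Z, settled at all times (K = 31.0 L mol⁻¹)

**Second flask.** A neighbouring flask charged with 0.024 M of D has a lower charge than zeta, so its charge position is −0.527. The same line, stretched beyond the runs, gives 19.3 %. The computed highest E there is 19.6 %.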